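The route rests on cutting the C8–C9 bond of ring A. Ring A holds a homoallylic alcohol (methylene C14 on C7, hydroxyl on C9) next to the C10 bromide, which is the signature of a carbonyl-ene reaction. A Lewis-acid type 2 ene cyclisation of an (R)-α-bromo aldehyde therefore closes ring A, creates the C14 methylene and sets C9 cis to the bromide in one operation. The precursor carries the isopropenyl group and the CMe2–CHBr–CHO chain on one carbon (C6) of a symmetric ketal-protected cyclohexanone; its two adjacent quaternary carbons come from an Ireland–Claisen rearrangement. C6 and C3 are set afterwards on ring B.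

Key step: step 8

Assumption (chemistry): chamigrene locants are used for all spiro compounds (ring B C1–C5, spiro C6, ring A C7–C11, methylene C14, chloromethyl C15), and ring B of ketone 16 is taken to sit in the chair with C11 equatorial and C7 axial (the other chair gives two syn-pentane contacts with a C11 methyl), which presses the axial hydrogen on C2 against C14 and leaves C4 as the kinetically open α-carbon.

Step 1
Reactants: 1 1,4-dioxaspiro[4.5]decane-8-carboxylic acid; 2 1-bromo-3-methylbut-2-ene (prenyl bromide)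
Product: 3 3-methylbut-2-en-1-yl 1,4-dioxaspiro[4.5]decane-8-carboxylate
Conditions: K2CO3, DMF, rt
Reagents that add atoms: none
Why: O-alkylation of a carboxylate (SN2) is fast at the primary allylic carbon and leaves the ketal untouched.

Step 2
Reactants: 3 3-methylbut-2-en-1-yl 1,4-dioxaspiro[4.5]decane-8-carboxylate
Product: 6 8-(2-methylbut-3-en-2-yl)-1,4-dioxaspiro[4.5]decane-8-carboxylic acid, via silyl ketene acetal 4 (not isolated), via trimethylsilyl ester 5 (not isolated)
Conditions: LiN(iPr)2, TMSCl, THF, −78 °C → 60 °C; then aq. citric acid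
Reagents that add atoms: none
Why: Ireland–Claisen rearrangement, in which the concerted [3,3] shift of the fully substituted ketene acetal joins the ring carbon (future C6) to the dimethyl-bearing allyl terminus (future C11), an established way to build two adjacent quaternary carbons; no stereocentre is formed.

Step 3
Reactants: 6 8-(2-methylbut-3-en-2-yl)-1,4-dioxaspiro[4.5]decane-8-carboxylic acid
Product: 8 1-[8-(2-methylbut-3-en-2-yl)-1,4-dioxaspiro[4.5]decan-8-yl]ethan-1-one, via dilithium diolate 7 (not isolated)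
Conditions: MeLi (3 equiv), Et2O/THF, 0 °C → rt; then H2O
Reagents that add atoms: methyllithium [Li]C
Why: addition of MeLi to a lithium carboxylate stops at the dilithium 1,1-diolate, so hydrolysis should give the methyl ketone without over-addition, the classical route to hindered methyl ketones.

Step 4
Reactants: 8 1-[8-(2-methylbut-3-en-2-yl)-1,4-dioxaspiro[4.5]decan-8-yl]ethan-1-one
Product: 9 8-(2-methylbut-3-en-2-yl)-8-(prop-1-en-2-yl)-1,4-dioxaspiro[4.5]decane
Conditions: Cp2Ti(μ-Cl)(μ-CH2)AlMe2, pyridine (cat.), THF/toluene, −40 °C → rt; then H2O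
Reagents that add atoms: Tebbe reagent C[Al-]1(C)C[Ti](C2C=CC=C2)(C2C=CC=C2)[Cl+]1
Why: Tebbe methylenation, whose small non-basic titanium methylidene converts hindered enolisable ketones, at a temperature low enough to keep the 1,5-diene product from Cope rearrangement.

Step 5
Reactants: 9 8-(2-methylbut-3-en-2-yl)-8-(prop-1-en-2-yl)-1,4-dioxaspiro[4.5]decane
Product: 11 3-methyl-3-[8-(prop-1-en-2-yl)-1,4-dioxaspiro[4.5]decan-8-yl]butan-1-ol, via alkyl(disiamyl)borane 10 (not isolated)
Conditions: Sia2BH (from BH3·SMe2 + 2-methylbut-2-ene), THF, 0 °C → rt; then NaOH, H2O2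
Reagents that add atoms: hydrogen peroxide OO
Why: hydroboration–oxidation with a bulky dialkylborane, which adds anti-Markovnikov to the monosubstituted vinyl group much faster than to the 1,1-disubstituted isopropenyl group on a quaternary carbon.

Step 6
Reactants: 11 3-methyl-3-[8-(prop-1-en-2-yl)-1,4-dioxaspiro[4.5]decan-8-yl]butan-1-ol
Product: 12 3-methyl-3-[8-(prop-1-en-2-yl)-1,4-dioxaspiro[4.5]decan-8-yl]butanal
Conditions: Dess–Martin periodinane, pyridine, CH2Cl2, 0 °C → rt
Reagents that add atoms: none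
Why: Dess–Martin oxidation stops at the aldehyde, and the pyridine buffer keeps the medium non-acidic so that neither the ketal nor the aldehyde/isopropenyl pair reacts.

Step 7
Reactants: 12 3-methyl-3-[8-(prop-1-en-2-yl)-1,4-dioxaspiro[4.5]decan-8-yl]butanal
Product: 13 (2R)-2-bromo-3-methyl-3-[8-(prop-1-en-2-yl)-1,4-dioxaspiro[4.5]decan-8-yl]butanal
Conditions: (R)-2-{bis[3,5-bis(trifluoromethyl)phenyl](trimethylsilyloxy)methyl}pyrrolidine (20 mol %), PhCO2H (20 mol %), 4,4-dibromo-2,6-di-tert-butylcyclohexa-2,5-dienone, CH2Cl2/pentane, −40 °C; cold short silica plug, used at once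
Reagents that add atoms: 4,4-dibromo-2,6-di-tert-butylcyclohexa-2,5-dienone CC(C)(C)C1=CC(Br)(Br)C=C(C(C)(C)C)C1=O
Why: enamine-mediated organocatalytic α-bromination, in which the bulky arm of the diarylprolinol silyl ether shields one face of the E-enamine so that the mild Br+ donor (inert to the isopropenyl group) attacks the open face; by the usual model in which the (S)-catalyst gives (S)-2-halo aldehydes, the (R)-catalyst should set C10 as R.

Step 8
Reactants: 13 (2R)-2-bromo-3-methyl-3-[8-(prop-1-en-2-yl)-1,4-dioxaspiro[4.5]decan-8-yl]butanal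
Product: 14 (9S,10R)-10-bromo-9-hydroxy-11,11-dimethyl-7-methylidenespiro[5.5]undecan-3-one ethylene ketal
Conditions: Me2AlCl (2.5 equiv), CH2Cl2, −78 °C; then aq. KNaC4H4O6
Reagents that add atoms: none
Why: Me2AlCl binds the aldehyde oxygen and the isopropenyl group reacts as the ene partner in a concerted, asynchronous process: its terminal CH2 (C8) bonds to C9 while a hydrogen of the allylic methyl moves to oxygen, so that this methyl becomes the C14 methylene. The closest known reaction type is the Me2AlCl-promoted type 2 carbonyl-ene cyclisation of δ,ε-unsaturated aldehydes bearing a 1,1-disubstituted alkene to 3-methylenecyclohexanols, and α-halo aldehydes are established enophiles under Lewis acid activation. Ring A closes as a six-membered ring in the type 2 mode (6-exo at the carbonyl, both alkene carbons C7 and C8 inside the new ring) through a bicyclic chair–chair transition state. The new stereocentre C9 is controlled by C10: hydrogen transfer requires an axial C9–O bond, and bromine stays equatorial, anti to the forming C8–C9 bond (polar Felkin–Anh model) and clear of the axial ring B methylene on C6, which should give the cis bromohydrin (9S,10R). The step needs this diastereoselectivity and retention at C10; the low temperature, the hindered α-hydrogen beside quaternary C11 and the proton-scavenging methyl groups on aluminium should secure retention, and the excess Lewis acid covers coordination to the ketal, which is inert at −78 °C.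

Step 9
Reactants: 14 (9S,10R)-10-bromo-9-hydroxy-11,11-dimethyl-7-methylidenespiro[5.5]undecan-3-one ethylene ketal
Product: 15 (9S,10R)-10-bromo-9-(tert-butyldimethylsilyloxy)-11,11-dimethyl-7-methylidenespiro[5.5]undecan-3-one ethylene ketal
Conditions: TBSOTf, 2,6-lutidine, CH2Cl2, −78 → 0 °C
Reagents that add atoms: tert-butyldimethylsilyl trifluoromethanesulfonate CC(C)(C)[Si](C)(C)OS(=O)(=O)C(F)(F)F
Why: silylation with a silyl triflate and a hindered pyridine base overcomes the shielding of the axial C9 hydroxyl, and the cis bromide cannot be displaced by the neighbouring oxygen.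

Step 10
Reactants: 15 (9S,10R)-10-bromo-9-(tert-butyldimethylsilyloxy)-11,11-dimethyl-7-methylidenespiro[5.5]undecan-3-one ethylene ketal
Product: 16 (9S,10R)-10-bromo-9-(tert-butyldimethylsilyloxy)-11,11-dimethyl-7-methylidenespiro[5.5]undecan-3-one
Conditions: PPTS, acetone/H2O, 60 °C
Reagents that add atoms: water O
Why: acid-catalysed hydrolysis of a dioxolane under PPTS is mild enough for the hindered secondary TBS ether and the exocyclic alkene.

Step 11
Reactants: 16 (9S,10R)-10-bromo-9-(tert-butyldimethylsilyloxy)-11,11-dimethyl-7-methylidenespiro[5.5]undecan-3-one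
Product: 17 (6S,9S,10R)-10-bromo-9-(tert-butyldimethylsilyloxy)-11,11-dimethyl-7-methylidene-3-(trimethylsilyloxy)spiro[5.5]undec-3-ene
Conditions: lithium (R,R)-bis(1-phenylethyl)amide (from the amine + n-BuLi), TMSCl (in situ), THF, −100 → −78 °C
Reagents that add atoms: chlorotrimethylsilane C[Si](C)(C)Cl
Why: enantiotopos-selective deprotonation by a chiral lithium amide with in situ silylation, where the (R,R)-base, which in 4-tert-butylcyclohexanone removes the corresponding axial hydrogen, takes the open axial hydrogen on C4 and not the one on C2 buried against C14, so that base and substrate reinforce each other and C6 becomes stereogenic with the enol ether on the C4 side.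

Step 12
Reactants: 17 (6S,9S,10R)-10-bromo-9-(tert-butyldimethylsilyloxy)-11,11-dimethyl-7-methylidene-3-(trimethylsilyloxy)spiro[5.5]undec-3-ene
Product: 18 (6S,9S,10R)-10-bromo-9-(tert-butyldimethylsilyloxy)-11,11-dimethyl-7-methylidenespiro[5.5]undec-4-en-3-one
Conditions: Pd(OAc)2 (1.1 equiv), MeCN, rt
Reagents that add atoms: none
Why: Saegusa–Ito oxidation, in which palladation of the silyl enol ether at C4 and β-hydride loss from C5 give the enone, locking the C6 configuration and leaving C2 as the only enolisable carbon of ring B.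

Step 13
Reactants: 18 (6S,9S,10R)-10-bromo-9-(tert-butyldimethylsilyloxy)-11,11-dimethyl-7-methylidenespiro[5.5]undec-4-en-3-one
Product: 19 (6S,9S,10R)-10-bromo-9-(tert-butyldimethylsilyloxy)-11,11-dimethyl-7-methylidene-3-(triethylsilyloxy)spiro[5.5]undeca-2,4-diene
Conditions: TESOTf, Et3N, CH2Cl2, 0 °C → rt
Reagents that add atoms: triethylsilyl trifluoromethanesulfonate CC[Si](CC)(CC)OS(=O)(=O)C(F)(F)F
Why: soft enolisation of an enone with a silyl triflate and an amine can only take the α′ hydrogen on C2, because the γ carbon C6 is quaternary, and gives the cross-conjugated 2-silyloxy diene.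

Step 14
Reactants: 19 (6S,9S,10R)-10-bromo-9-(tert-butyldimethylsilyloxy)-11,11-dimethyl-7-methylidene-3-(triethylsilyloxy)spiro[5.5]undeca-2,4-diene
Product: 21 (2R,6S,9S,10R)-10-bromo-9-(tert-butyldimethylsilyloxy)-11,11-dimethyl-7-methylidene-2-(triethylsilyloxy)spiro[5.5]undec-4-en-3-one, via silyloxy epoxide 20 (not isolated)
Conditions: mCPBA (1.05 equiv), NaHCO3, CH2Cl2, −20 °C
Reagents that add atoms: 3-chloroperbenzoic acid OOC(=O)c1cccc(Cl)c1
Why: Rubottom oxidation, in which the peracid takes the electron-rich C2=C3 enol ether bond in preference to the other alkenes, from the face away from C7 and C14, and the epoxide opens with 1,4-silyl shift; the C2 centre formed here is erased in step 18.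

Step 15
Reactants: 21 (2R,6S,9S,10R)-10-bromo-9-(tert-butyldimethylsilyloxy)-11,11-dimethyl-7-methylidene-2-(triethylsilyloxy)spiro[5.5]undec-4-en-3-one
Product: 22 (2R,6R,9S,10R)-10-bromo-9-(tert-butyldimethylsilyloxy)-11,11-dimethyl-7-methylidene-2-(triethylsilyloxy)spiro[5.5]undecan-3-one
Conditions: [(Ph3P)CuH]6, toluene, H2O (trace), rt
Reagents that add atoms: none
Why: copper hydride conjugate reduction delivers hydride only to C5 of the enone and leaves the isolated alkene, the alkyl bromide and both silyl ethers untouched.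

Step 16
Reactants: 22 (2R,6R,9S,10R)-10-bromo-9-(tert-butyldimethylsilyloxy)-11,11-dimethyl-7-methylidene-2-(triethylsilyloxy)spiro[5.5]undecan-3-one
Product: 23 (2R,3R,6R,9S,10R)-10-bromo-9-(tert-butyldimethylsilyloxy)-3,15-epoxy-3,11,11-trimethyl-7-methylidene-2-(triethylsilyloxy)spiro[5.5]undecane (oxirane C3–O–C15)
Conditions: Me3S(O)I, NaH, DMSO/THF, rt
Reagents that add atoms: trimethylsulfoxonium iodide C[S+](C)(C)=O.[I-]
Why: Corey–Chaykovsky epoxidation with the sulfoxonium ylide, whose reversible addition lets the betaine with an equatorial C3–C15 bond close to the oxirane with axial oxygen, which in the ring B chair with C11 equatorial is the 3R epoxide that maps onto 3S of the target.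

Step 17
Reactants: 23 (2R,3R,6R,9S,10R)-10-bromo-9-(tert-butyldimethylsilyloxy)-3,15-epoxy-3,11,11-trimethyl-7-methylidene-2-(triethylsilyloxy)spiro[5.5]undecane
Product: 25 (2R,3S,6R,9S,10R)-10-bromo-9-(tert-butyldimethylsilyloxy)-3-(chloromethyl)-11,11-dimethyl-7-methylidenespiro[5.5]undecane-2,3-diol, via chlorohydrin triethylsilyl ether 24 (not isolated)
Conditions: LiCl, AcOH, THF, rt; then dilute aq. HCl, 0 °C
Reagents that add atoms: lithium chloride [Li+].[Cl-]
Why: acid-assisted SN2 opening of the terminal epoxide by chloride at the unhindered CH2 (C15) keeps the C3 configuration, and brief aqueous acid then removes the triethylsilyl ether while the hindered TBS ether stays.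

Step 18
Reactants: 25 (2R,3S,6R,9S,10R)-10-bromo-9-(tert-butyldimethylsilyloxy)-3-(chloromethyl)-11,11-dimethyl-7-methylidenespiro[5.5]undecane-2,3-diol
Product: 26 (3S,6R,9S,10R)-10-bromo-9-(tert-butyldimethylsilyloxy)-3-(chloromethyl)-3-hydroxy-11,11-dimethyl-7-methylidenespiro[5.5]undecan-2-one
Conditions: IBX, DMSO, rt
Reagents that add atoms: none
Why: IBX oxidation turns the secondary C2 alcohol of a 1,2-diol into the ketone without C–C cleavage, the tertiary C3 alcohol cannot be oxidised, and the neutral medium does not close the chlorohydrin to an epoxide.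

Step 19
Reactants: 26 (3S,6R,9S,10R)-10-bromo-9-(tert-butyldimethylsilyloxy)-3-(chloromethyl)-3-hydroxy-11,11-dimethyl-7-methylidenespiro[5.5]undecan-2-one
Product: 27 (3S,6R,9S,10R)-10-bromo-3-(chloromethyl)-3,9-dihydroxy-11,11-dimethyl-7-methylidenespiro[5.5]undecan-2-one (CNP0273087.1)
Conditions: HF·pyridine, THF, 0 °C → rt
Reagents that add atoms: none
Why: fluoride desilylation under acidic rather than basic conditions removes the TBS group without epoxide formation from the chlorohydrin or α-ketol rearrangement.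

Compound list
1 | 1,4-dioxaspiro[4.5]decane-8-carboxylic acid | OC(=O)C1CCC2(CC1)OCCO2 | starting material
2 | 1-bromo-3-methylbut-2-ene | CC(C)=CCBr | starting material
3 | 3-methylbut-2-en-1-yl 1,4-dioxaspiro[4.5]decane-8-carboxylate | CC(C)=CCOC(=O)C1CCC2(CC1)OCCO2 | intermediate
4 | silyl ketene acetal of 3 | CC(C)=CCOC(O[Si](C)(C)C)=C1CCC2(CC1)OCCO2 | intermediate
5 | trimethylsilyl 8-(2-methylbut-3-en-2-yl)-1,4-dioxaspiro[4.5]decane-8-carboxylate | C=CC(C)(C)C1(C(=O)O[Si](C)(C)C)CCC2(CC1)OCCO2 | intermediate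
6 | 8-(2-methylbut-3-en-2-yl)-1,4-dioxaspiro[4.5]decane-8-carboxylic acid | C=CC(C)(C)C1(C(=O)O)CCC2(CC1)OCCO2 | intermediate
7 | dilithium 1-[8-(2-methylbut-3-en-2-yl)-1,4-dioxaspiro[4.5]decan-8-yl]ethane-1,1-diolate | C=CC(C)(C)C1(C(C)(O[Li])O[Li])CCC2(CC1)OCCO2 | intermediate
8 | 1-[8-(2-methylbut-3-en-2-yl)-1,4-dioxaspiro[4.5]decan-8-yl]ethan-1-one | C=CC(C)(C)C1(C(C)=O)CCC2(CC1)OCCO2 | intermediate
9 | 8-(2-methylbut-3-en-2-yl)-8-(prop-1-en-2-yl)-1,4-dioxaspiro[4.5]decane | C=CC(C)(C)C1(C(C)=C)CCC2(CC1)OCCO2 | intermediate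
10 | bis(3-methylbutan-2-yl){3-methyl-3-[8-(prop-1-en-2-yl)-1,4-dioxaspiro[4.5]decan-8-yl]butyl}borane | CC(C)C(C)B(CCC(C)(C)C1(C(C)=C)CCC2(CC1)OCCO2)C(C)C(C)C | intermediate
11 | 3-methyl-3-[8-(prop-1-en-2-yl)-1,4-dioxaspiro[4.5]decan-8-yl]butan-1-ol | OCCC(C)(C)C1(C(C)=C)CCC2(CC1)OCCO2 | intermediate
12 | 3-methyl-3-[8-(prop-1-en-2-yl)-1,4-dioxaspiro[4.5]decan-8-yl]butanal | O=CCC(C)(C)C1(C(C)=C)CCC2(CC1)OCCO2 | intermediate
13 | (2R)-2-bromo-3-methyl-3-[8-(prop-1-en-2-yl)-1,4-dioxaspiro[4.5]decan-8-yl]butanal | O=C[C@H](Br)C(C)(C)C1(C(C)=C)CCC2(OCCO2)CC1 | intermediate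
14 | (9S,10R)-10-bromo-9-hydroxy-11,11-dimethyl-7-methylidenespiro[5.5]undecan-3-one ethylene ketal | C=C1C[C@H](O)[C@H](Br)C(C)(C)C12CCC3(OCCO3)CC2 | intermediate
15 | (9S,10R)-10-bromo-9-(tert-butyldimethylsilyloxy)-11,11-dimethyl-7-methylidenespiro[5.5]undecan-3-one ethylene ketal | C=C1C[C@H](O[Si](C)(C)C(C)(C)C)[C@H](Br)C(C)(C)C12CCC3(OCCO3)CC2 | intermediate
16 | (9S,10R)-10-bromo-9-(tert-butyldimethylsilyloxy)-11,11-dimethyl-7-methylidenespiro[5.5]undecan-3-one | C=C1C[C@H](O[Si](C)(C)C(C)(C)C)[C@H](Br)C(C)(C)C12CCC(=O)CC2 | intermediate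
17 | (6S,9S,10R)-10-bromo-9-(tert-butyldimethylsilyloxy)-11,11-dimethyl-7-methylidene-3-(trimethylsilyloxy)spiro[5.5]undec-3-ene | C=C1C[C@H](O[Si](C)(C)C(C)(C)C)[C@H](Br)C(C)(C)[C@@]12CC=C(O[Si](C)(C)C)CC2 | intermediate
18 | (6S,9S,10R)-10-bromo-9-(tert-butyldimethylsilyloxy)-11,11-dimethyl-7-methylidenespiro[5.5]undec-4-en-3-one | C=C1C[C@H](O[Si](C)(C)C(C)(C)C)[C@H](Br)C(C)(C)[C@@]12C=CC(=O)CC2 | intermediate
19 | (6S,9S,10R)-10-bromo-9-(tert-butyldimethylsilyloxy)-11,11-dimethyl-7-methylidene-3-(triethylsilyloxy)spiro[5.5]undeca-2,4-diene | C=C1C[C@H](O[Si](C)(C)C(C)(C)C)[C@H](Br)C(C)(C)[C@@]12C=CC(O[Si](CC)(CC)CC)=CC2 | intermediate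
20 | (2R,3R,6S,9S,10R)-2,3-epoxide of 19 (oxygen on the face away from C7) | C=C1C[C@H](O[Si](C)(C)C(C)(C)C)[C@H](Br)C(C)(C)[C@@]12C=C[C@]3(O[Si](CC)(CC)CC)O[C@@H]3C2 | intermediate
21 | (2R,6S,9S,10R)-10-bromo-9-(tert-butyldimethylsilyloxy)-11,11-dimethyl-7-methylidene-2-(triethylsilyloxy)spiro[5.5]undec-4-en-3-one | C=C1C[C@H](O[Si](C)(C)C(C)(C)C)[C@H](Br)C(C)(C)[C@@]12C=CC(=O)[C@H](O[Si](CC)(CC)CC)C2 | intermediate
22 | (2R,6R,9S,10R)-10-bromo-9-(tert-butyldimethylsilyloxy)-11,11-dimethyl-7-methylidene-2-(triethylsilyloxy)spiro[5.5]undecan-3-one | C=C1C[C@H](O[Si](C)(C)C(C)(C)C)[C@H](Br)C(C)(C)[C@@]12CCC(=O)[C@H](O[Si](CC)(CC)CC)C2 | intermediate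
23 | (2R,3R,6R,9S,10R)-10-bromo-9-(tert-butyldimethylsilyloxy)-3,15-epoxy-3,11,11-trimethyl-7-methylidene-2-(triethylsilyloxy)spiro[5.5]undecane | C=C1C[C@H](O[Si](C)(C)C(C)(C)C)[C@H](Br)C(C)(C)[C@@]12CC[C@@]3(CO3)[C@H](O[Si](CC)(CC)CC)C2 | intermediate
24 | (2R,3S,6R,9S,10R)-10-bromo-9-(tert-butyldimethylsilyloxy)-3-(chloromethyl)-11,11-dimethyl-7-methylidene-2-(triethylsilyloxy)spiro[5.5]undecan-3-ol | C=C1C[C@H](O[Si](C)(C)C(C)(C)C)[C@H](Br)C(C)(C)[C@@]12CC[C@@](O)(CCl)[C@H](O[Si](CC)(CC)CC)C2 | intermediate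
25 | (2R,3S,6R,9S,10R)-10-bromo-9-(tert-butyldimethylsilyloxy)-3-(chloromethyl)-11,11-dimethyl-7-methylidenespiro[5.5]undecane-2,3-diol | C=C1C[C@H](O[Si](C)(C)C(C)(C)C)[C@H](Br)C(C)(C)[C@@]12CC[C@@](O)(CCl)[C@H](O)C2 | intermediate
26 | (3S,6R,9S,10R)-10-bromo-9-(tert-butyldimethylsilyloxy)-3-(chloromethyl)-3-hydroxy-11,11-dimethyl-7-methylidenespiro[5.5]undecan-2-one | C=C1C[C@H](O[Si](C)(C)C(C)(C)C)[C@H](Br)C(C)(C)[C@@]12CC[C@@](O)(CCl)C(=O)C2 | intermediate
27 | (3S,6R,9S,10R)-10-bromo-3-(chloromethyl)-3,9-dihydroxy-11,11-dimethyl-7-methylidenespiro[5.5]undecan-2-one | C=C1C[C@H](O)[C@H](Br)C(C)(C)[C@@]12CC[C@@](O)(CCl)C(=O)C2 | target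

Total step count: 19. Longest linear sequence: 19 steps (from 1).

Steps most likely to fail

Step 8. The Lewis acid may enolise the α-bromo aldehyde before it cyclises, which would erase the C10 configuration, or the ketal may ionise and engage the alkene. The fallback makes the same C8–C9 bond by an intramolecular Hosomi–Sakurai reaction, where the more nucleophilic allylsilane allows a weaker activator. It sets out from ketone 8. KN(SiMe3)2 and PhNTf2 should give the enol triflate F1. Kumada coupling with Me3SiCH2MgCl and Pd(PPh3)4 should give the allylsilane F2. The operations of steps 5 to 7 (Sia2BH then H2O2, Dess–Martin oxidation, organocatalytic bromination) should then give the silyl alcohol F3, the silyl aldehyde F4 and the silyl bromo aldehyde F5. BF3·OEt2 at −78 °C should close ring A with loss of the silyl group, the nucleophile again adding anti to the C–Br bond, and the route is rejoined at 14.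

Step 7. Enamine formation at the doubly neopentyl aldehyde may be slow, and the amine may then epimerise the product, eroding the enantiomeric purity on which the whole route depends. The fallback is an auxiliary-controlled bromination that sets out from aldehyde 12. Pinnick oxidation (NaClO2, NaH2PO4, 2-methylbut-2-ene) should give the acid F6. Its mixed pivalic anhydride should acylate lithiated (R)-4-benzyloxazolidin-2-one to the imide F7. The dibutylboron enolate (Bu2BOTf, iPr2NEt) is brominated with NBS at −78 °C to the bromo imide F8. LiBH4 in wet Et2O at 0 °C should cleave the auxiliary to the bromohydrin F9, and Dess–Martin oxidation returns the route to 13.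

Step 11. Arm selection may be weak if ring B reacts through another conformer, which would give a mixture of C6 epimers. The fallback replaces asymmetric deprotonation by separation and recycling, and sets out from ketone 16. LiN(iPr)2 with TMSCl should give 17 together with the regioisomeric enol ether F10. Pd(OAc)2 should convert the pair into 18 and the epimeric enone F11, which are diastereomers and are separated by chromatography. F11 is returned to 16 with [(Ph3P)CuH]6, and the route continues from 18.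

Further compounds
F1 | step 8 | enol triflate: 1-[8-(2-methylbut-3-en-2-yl)-1,4-dioxaspiro[4.5]decan-8-yl]ethenyl trifluoromethanesulfonate | C=CC(C)(C)C1(C(=C)OS(=O)(=O)C(F)(F)F)CCC2(CC1)OCCO2
F2 | step 8 | allylsilane: trimethyl{2-[8-(2-methylbut-3-en-2-yl)-1,4-dioxaspiro[4.5]decan-8-yl]prop-2-en-1-yl}silane | C=CC(C)(C)C1(C(=C)C[Si](C)(C)C)CCC2(CC1)OCCO2
F3 | step 8 | silyl alcohol: 3-methyl-3-{8-[3-(trimethylsilyl)prop-1-en-2-yl]-1,4-dioxaspiro[4.5]decan-8-yl}butan-1-ol | OCCC(C)(C)C1(C(=C)C[Si](C)(C)C)CCC2(CC1)OCCO2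
F4 | step 8 | silyl aldehyde: 3-methyl-3-{8-[3-(trimethylsilyl)prop-1-en-2-yl]-1,4-dioxaspiro[4.5]decan-8-yl}butanal | O=CCC(C)(C)C1(C(=C)C[Si](C)(C)C)CCC2(CC1)OCCO2
F5 | step 8 | silyl bromo aldehyde: (2R)-2-bromo-3-methyl-3-{8-[3-(trimethylsilyl)prop-1-en-2-yl]-1,4-dioxaspiro[4.5]decan-8-yl}butanal | O=C[C@H](Br)C(C)(C)C1(C(=C)C[Si](C)(C)C)CCC2(OCCO2)CC1
F6 | step 7 | acid: 3-methyl-3-[8-(prop-1-en-2-yl)-1,4-dioxaspiro[4.5]decan-8-yl]butanoic acid | OC(=O)CC(C)(C)C1(C(C)=C)CCC2(OCCO2)CC1
F7 | step 7 | imide: (4R)-4-benzyl-3-{3-methyl-3-[8-(prop-1-en-2-yl)-1,4-dioxaspiro[4.5]decan-8-yl]butanoyl}-1,3-oxazolidin-2-one | O=C(CC(C)(C)C1(C(C)=C)CCC2(OCCO2)CC1)N1[C@H](Cc2ccccc2)COC1=O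
F8 | step 7 | bromo imide: (4R)-4-benzyl-3-{(2R)-2-bromo-3-methyl-3-[8-(prop-1-en-2-yl)-1,4-dioxaspiro[4.5]decan-8-yl]butanoyl}-1,3-oxazolidin-2-one | O=C([C@H](Br)C(C)(C)C1(C(C)=C)CCC2(OCCO2)CC1)N1[C@H](Cc2ccccc2)COC1=O
F9 | step 7 | bromohydrin: (2R)-2-bromo-3-methyl-3-[8-(prop-1-en-2-yl)-1,4-dioxaspiro[4.5]decan-8-yl]butan-1-ol | OC[C@H](Br)C(C)(C)C1(C(C)=C)CCC2(OCCO2)CC1
F10 | step 11 | regioisomeric enol ether: C2=C3 trimethylsilyl enol ether of 16 (C6 epimeric series) | C=C1C[C@H](O[Si](C)(C)C(C)(C)C)[C@H](Br)C(C)(C)[C@@]12CCC(O[Si](C)(C)C)=CC2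
F11 | step 11 | epimeric enone: C1=C2 enone of 16 (C6 epimer of 18) | C=C1C[C@H](O[Si](C)(C)C(C)(C)C)[C@H](Br)C(C)(C)[C@@]12CCC(=O)C=C2
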